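## Structural features

4-Methylhydroatrovirinone (C26H32O8) is an achiral diaryl ether of two benzene rings joined through a single oxygen; ring positions are written a1–a6 and b1–b6 in lower case to keep them apart from compound labels. Ring A is a methyl benzoate (ester on a1) with free hydroxyls on a2 and a4 and the ether oxygen on a6, that is, a phloroglucinol acylated once and arylated once. Ring B is fully substituted: ether oxygen on b1, free hydroxyl on b2, two adjacent 3-methylbut-2-enyl (prenyl) groups on b3 and b4, methoxy groups on b5 and b6. There is no stereocentre, so the problem is one of regiochemistry and chemoselectivity. The fragile parts are the prenyl alkenes next to a free phenol (acid closes them to chromans), the b2-hydroxy/b5-methoxy pair (a hydroquinone monomethyl ether, easily oxidised to a quinone) and the salicylate-type ester. The real difficulty is the ether bond, which has four ortho substituents on two electron-rich rings, together with the placement of six substituents around ring B. The key step uses the fact that the ester carbon on a1 and the hydroxyl on b2 both sit ortho to the ether oxygen. If the ester carbon is bonded to b1 instead, the molecule is a benzophenone whose a6 oxygen can be joined to b1 by oxidation of the b2 phenol, after which methoxide can cut the carbonyl–b1 bond.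

## Logic of the disconnections

**19 to 18.** The ester C–OCH3 bond is cut and the ester carbon is rejoined to b1, which turns ring B into a cyclohexadienone and gives spiro diketone 18. The cut is made here because the forward reaction, a retro-Claisen cleavage, is driven by rearomatisation of ring B and delivers ester, ether and b2 phenol together in a last step that needs no protecting group. The demand is that methoxide adds to the furanone carbonyl and not to the dienone carbonyl.

**18 to 17.** The bond between the a6 oxygen and b1 is cut, which removes the only ring and the only stereocentre formed in the route and leads to benzophenone 17. The hard intermolecular ether coupling becomes an intramolecular five-membered ring closure on an oxidised phenol. The forward step must oxidise the b2 phenol selectively and trap the cation at b1 before anything else reacts. The formulae confirm that the three structures fit each other (17 C25H30O7, 18 C25H28O7, 19 C26H32O8), so none needed correction. 17 is kept without protecting groups: ring A is symmetric, so either ortho hydroxyl can close, and any group left on ring A would have to be removed with acid after the unchelated b2 phenol and the ether exist.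

**17 to 16.** Three aryl O–CH2OCH3 bonds on ring A are restored. The acetals are needed to make ring A a carbon nucleophile. They are removed at the benzophenone stage, where the b2 hydroxyl is held by the ketone and is least able to attack the neighbouring prenyl group. The forward step must be mild enough for two prenyl groups.

**16 to 15.** The b5 O–CH3 bond is cut, giving hydroquinone 15. Both oxygens of the hydroquinone are thus available as carriers for the prenyl groups. The forward step must methylate one of two hydroxyls, and the hydrogen bond from the b2 hydroxyl to the ketone provides the difference.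

**15 to 13.** The b3–CH2 and b4–CH2 bonds are cut and each prenyl group is returned to the adjacent oxygen as a tertiary allyl ether. Two C–C bonds on a crowded ring are thereby traded for two O-alkylations. The forward double Claisen shift must go only to b3 and b4, which is secured because b1 (acyl) and b6 (methoxy) are blocked.

**13 to 8 and 10.** The bond between the carbonyl carbon and a1 is cut, by way of carbinol 12 and aryllithium 11. The molecule falls into two arenes of similar size. The addition is placed on 8, where both ring B oxygens are still ethers, so no hydroxyl has to be protected for the organolithium step. This is the main change made to the way to 17. The forward step joins two doubly ortho-substituted partners, which an aldehyde electrophile tolerates.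

**8 to 5 and 6.** The two aryl O–C(CH3)2 bonds are cut, by way of bis-alkyne 7. The tertiary ethers come from 6 by copper-catalysed substitution and semihydrogenation. The demand is that the hydroxyl hydrogen-bonded to the formyl group is alkylated as well.

**5 to 1, and 10 to 9.** The b1–CHO bond is cut, by way of 4, 3 and 2. The formyl group blocks b1 during the Claisen step and later becomes the ester carbon. It is introduced by lithiation between two oxygens of 2, the bis-acetal of 1. The demand is lithiation at the doubly flanked position. The three acetal O–C bonds of 10 are cut to give 9.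

## Other disconnections considered

**Alternative 1:** The cut runs through ring B at the b2–b3 bond, so that ring B comes from a four-membered ring.

- **Forward key step.** Cyclobutenone A2 would be heated. A 4π ring opening gives a dienylketene, a 6π closure joins the ketene carbon (b2) to the alkene terminus (b3), and tautomerisation gives phenol A1. Acid would then remove two methoxymethyl groups to reach 19. A2 would come from dimethyl squarate A3 by exchange of one methoxy group for the ring A aryloxy group, 1,2-addition of an alkenyllithium carrying both prenyl groups, and O-methylation.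
- **In favour.** Every ring B substituent is placed by the connectivity of A2. The ether is made early by addition–elimination on a vinylogous ester. The key step is a neutral thermal pericyclic cascade with no oxidant; on this chemoselectivity point the alternative is the better plan. The electronic bias of the organolithium addition is also right, since the carbonyl vinylogous to the weaker aryloxy donor is the more electrophilic.
- **Against.** The aryloxy exchange needs a hindered, internally hydrogen-bonded phenol as nucleophile. The alkenyllithium has two doubly allylic methylenes, needs its own sequence and can isomerise into conjugation. The aryloxide can be displaced by excess organolithium. The route ends with acid treatment of A1, whose b2 phenol is electron-rich, ortho to a prenyl group and has no carbonyl to hydrogen-bond to.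
- **Comparison.** Structurally it builds ring B from small pieces, while the chosen plan buys both rings. Mechanistically it replaces one uncertain oxidation by several organometallic steps. The step count would be about equal, but the chosen plan ends with a base step free of protecting groups, whereas this one ends with its most delicate deprotection.

**Alternative 2:** The cuts are the b3–CH2 and b4–CH2 bonds, made on the finished diaryl ether.

- **Forward key step.** Heating bis(tertiary allyl) ether A5 would cause two aromatic Claisen shifts (b2 oxygen to b3, b5 oxygen to b4) to give hydroquinone A4. Methylation at b5 and acid removal of two acetals would follow.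
- **In favour.** The pericyclic step is the same reaction as step 9 of the chosen plan, with both wrong ortho positions blocked; on this step the two plans are equal. No oxidative dearomatisation is needed, which removes the largest risk of the chosen plan; on that point the alternative is better.
- **Against.** It presupposes the ether with four ortho substituents, to be made by copper- or palladium-mediated coupling or by nucleophilic aromatic substitution between two hindered partners. This is the bond that is hardest to form intermolecularly. In A4 neither the b2 nor the b5 hydroxyl is bonded to a carbonyl and both have similar neighbours, so nothing distinguishes them for methylation; in 15 the ketone ties up the b2 hydroxyl. The final acid step again meets an unchelated ortho-prenylphenol.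
- **Comparison.** Both plans use the same ring B logic and differ in what blocks b1. The acyl group of the chosen plan also controls the methylation and becomes the ester; an aryloxy group cannot do that. The alternative is all ground-state two-electron chemistry and needs no electrolysis. The step count would be similar, with two steps of doubtful selectivity against one.

**Alternative 3:** Ring A is cut at the a3–a4 bond and traced back to an open chain.

- **Forward key step.** A hindered amide base would deprotonate the acetyl methyl group (a3) of glutaconate A7. The enolate attacks the ester carbonyl of the CH2CO2CH3 arm (a4), closing ring A by a Dieckmann-type condensation, and enolisation gives resorcinol A6. Removal of the acetal on b2 would give 19. A7 would come from addition–elimination of the ring B phenol A8 to an activated five-carbon acceptor, then C-acetylation.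
- **In favour.** Ring A appears with both hydroxyls free and the ester in place, so it needs no protecting groups; this is better than the three acetals of the chosen plan. The ether oxygen is attached to an activated alkene carbon, not to an arene. There is no oxidation.
- **Against.** A8 is a pentasubstituted, air-sensitive phenol. Its synthesis needs all the ring B work of the chosen plan plus conversion of the b1 carbon substituent into oxygen and differentiation of two adjacent oxygens. In A7 the methylene between the enol ether carbon and the ester is more acidic than the acetyl methyl, so the useful enolate needs a dianion or kinetic control. The aryloxide is a leaving group and can be expelled. The last step is again acid next to a prenyl group, though for one acetal only.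
- **Comparison.** Structurally the plan is linear and builds the easy ring from scratch. Mechanistically it is familiar base-mediated carbonyl chemistry, easier to troubleshoot than an electrolysis, and equal to the chosen plan in ending with an aromatisation-driven step. It is clearly longer, since A8 alone needs about as many steps as the chosen route needs to reach 16.

Key step: step 12

Assumption: 18 is made and used as a racemate, because its only stereocentre is destroyed in step 13 and 19 is achiral.

## Route

Step 1
Reactants: 1 2-methoxyhydroquinone (2-methoxybenzene-1,4-diol)
Product: 2 2-methoxy-1,4-bis(methoxymethoxy)benzene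
Conditions: MOMCl (2.5 equiv), i-Pr2NEt (3 equiv), CH2Cl2, 0 °C → rt, N2
Reagents that add atoms: chloromethyl methyl ether, COCCl
Why: Base-mediated O-alkylation of both phenols by a reactive α-chloro ether (Williamson-type acetal formation); the amine base limits air oxidation of the hydroquinone, and the two acetals are the directing groups for step 2.

Step 2
Reactants: 2 2-methoxy-1,4-bis(methoxymethoxy)benzene
Product: 4 2-methoxy-3,6-bis(methoxymethoxy)benzaldehyde, via aryllithium 3 (not isolated)
Conditions: n-BuLi (1.15 equiv), THF, 0 °C, 1 h; DMF, −78 °C → rt; aq. NH4Cl
Reagents that add atoms: N,N-dimethylformamide, CN(C)C=O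
Why: Directed ortho-metalation: the hydrogen between the methoxy and a methoxymethoxy group is flanked by two coordinating oxygens and is the most acidic, as in 1,2,4-trialkoxybenzenes; the aryllithium is formylated by DMF and the hemiaminal collapses on work-up.

Step 3
Reactants: 4 2-methoxy-3,6-bis(methoxymethoxy)benzaldehyde
Product: 5 3,6-dihydroxy-2-methoxybenzaldehyde
Conditions: HCl (1.25 M in MeOH), rt → 40 °C, N2; aqueous work-up
Reagents that add atoms: none
Why: Acid-catalysed acetal exchange transfers both methoxymethyl groups to methanol; nothing acid-sensitive is present yet, and any dimethyl acetal of the aldehyde reverts on aqueous work-up.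

Step 4
Reactants: 5 3,6-dihydroxy-2-methoxybenzaldehyde; 6 3-chloro-3-methylbut-1-yne
Product: 7 2-methoxy-3,6-bis[(2-methylbut-3-yn-2-yl)oxy]benzaldehyde
Conditions: 6 (3 equiv), CuCl2·2H2O (1 mol %), DBU (3.5 equiv), MeCN, 0 °C → rt
Reagents that add atoms: none
Why: Copper-catalysed propargylic substitution of the tertiary chloride by the phenoxides, the standard route to aryl 1,1-dimethylpropargyl ethers; the hydroxyl hydrogen-bonded to the formyl group reacts more slowly, hence the excess of 6 and DBU.

Step 5
Reactants: 7 2-methoxy-3,6-bis[(2-methylbut-3-yn-2-yl)oxy]benzaldehyde
Product: 8 2-methoxy-3,6-bis[(2-methylbut-3-en-2-yl)oxy]benzaldehyde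
Conditions: H2 (1 atm), Pd/CaCO3 poisoned with Pb(OAc)2 (Lindlar catalyst), quinoline, EtOAc, rt, stopped after 2 equiv H2
Reagents that add atoms: none
Why: Lindlar semihydrogenation stops at the alkene for terminal alkynes; aldehyde and aryl ethers are inert, and the temperature stays below 40 °C so that the tertiary allyl ethers do not rearrange yet.

Step 6
Reactants: 9 phloroglucinol (benzene-1,3,5-triol)
Product: 10 1,3,5-tris(methoxymethoxy)benzene
Conditions: MOMCl (3.6 equiv), i-Pr2NEt (4.5 equiv), DMF, 0 °C → rt
Reagents that add atoms: chloromethyl methyl ether, COCCl
Why: Threefold O-alkylation by the hard α-chloro ether, which favours oxygen over the nucleophilic ring carbons of phloroglucinol; the acetals later direct lithiation and leave together in step 11.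

Step 7
Reactants: 10 1,3,5-tris(methoxymethoxy)benzene; 8 2-methoxy-3,6-bis[(2-methylbut-3-en-2-yl)oxy]benzaldehyde
Product: 12 {2-methoxy-3,6-bis[(2-methylbut-3-en-2-yl)oxy]phenyl}[2,4,6-tris(methoxymethoxy)phenyl]methanol (racemic), via aryllithium 11 (not isolated)
Conditions: 10 (1.3 equiv), n-BuLi (1.25 equiv), THF, 0 °C, 1 h; then 8, −78 → 0 °C; aq. NH4Cl
Reagents that add atoms: none
Why: Directed ortho-metalation of 10 between two methoxymethoxy groups gives a chelate-stabilised aryllithium that adds 1,2 to the non-enolisable aldehyde; 8 has no acidic hydrogen, so no extra protection is needed, and the racemic carbinol centre disappears in step 8.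

Step 8
Reactants: 12 {2-methoxy-3,6-bis[(2-methylbut-3-en-2-yl)oxy]phenyl}[2,4,6-tris(methoxymethoxy)phenyl]methanol
Product: 13 {2-methoxy-3,6-bis[(2-methylbut-3-en-2-yl)oxy]phenyl}[2,4,6-tris(methoxymethoxy)phenyl]methanone
Conditions: Dess–Martin periodinane (1.3 equiv), NaHCO3, CH2Cl2, 0 °C → rt
Reagents that add atoms: none
Why: Dess–Martin oxidation of a hindered secondary diaryl carbinol to the ketone under buffered conditions that spare the tertiary allyl ethers, the acetals and the terminal alkenes.

Step 9
Reactants: 13 {2-methoxy-3,6-bis[(2-methylbut-3-en-2-yl)oxy]phenyl}[2,4,6-tris(methoxymethoxy)phenyl]methanone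
Product: 15 [2,5-dihydroxy-6-methoxy-3,4-bis(3-methylbut-2-enyl)phenyl][2,4,6-tris(methoxymethoxy)phenyl]methanone, via mono-rearranged phenol 14 (not isolated)
Conditions: degassed toluene, 110–120 °C (sealed vessel), argon
Reagents that add atoms: none
Why: Two aromatic Claisen rearrangements ([3,3] shifts, each followed by tautomerisation): the ether on b5 can deliver its allyl unit only to b4 because b6 carries OMe, and the ether on b2 only to b3 because b1 carries the ketone, the tertiary terminus ending as the prenyl group each time. The order of the two shifts is immaterial, and neutral degassed conditions protect the acetals and the hydroquinone.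

Step 10
Reactants: 15 [2,5-dihydroxy-6-methoxy-3,4-bis(3-methylbut-2-enyl)phenyl][2,4,6-tris(methoxymethoxy)phenyl]methanone
Product: 16 [2-hydroxy-5,6-dimethoxy-3,4-bis(3-methylbut-2-enyl)phenyl][2,4,6-tris(methoxymethoxy)phenyl]methanone
Conditions: MeI (1.3 equiv), K2CO3 (1.2 equiv), acetone, rt, argon
Reagents that add atoms: iodomethane, CI
Why: Williamson methylation under weak base: the b2 hydroxyl is held in a hydrogen bond to the ketone and is far less nucleophilic, so the methyl group should go to the free b5 hydroxyl, the usual selectivity of 2,5-dihydroxyaryl ketones.

Step 11
Reactants: 16 [2-hydroxy-5,6-dimethoxy-3,4-bis(3-methylbut-2-enyl)phenyl][2,4,6-tris(methoxymethoxy)phenyl]methanone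
Product: 17 [2-hydroxy-5,6-dimethoxy-3,4-bis(3-methylbut-2-enyl)phenyl](2,4,6-trihydroxyphenyl)methanone
Conditions: HCl (ca. 0.3 M in MeOH), 0 °C → rt, argon; NaHCO3 quench
Reagents that add atoms: none
Why: Acid-catalysed acetal exchange to methanol removes the three methoxymethyl groups, the two ortho to the ketone being the most labile; dilute acid at or below room temperature is used because the b3 prenyl group could otherwise cyclise onto the b2 hydroxyl, which is deactivated here by its hydrogen bond to the ketone.

Step 12
Reactants: 17 [2-hydroxy-5,6-dimethoxy-3,4-bis(3-methylbut-2-enyl)phenyl](2,4,6-trihydroxyphenyl)methanone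
Product: 18 4,6-dihydroxy-5',6'-dimethoxy-3',4'-bis(3-methylbut-2-enyl)spiro[1-benzofuran-2,1'-cyclohexa-3',5'-diene]-2',3-dione (racemic)
Conditions: undivided cell, graphite anode, Pt cathode, Bu4NBF4 (0.1 M), (CF3)2CHOH, substrate 5 mM, constant current ca. 2 mA cm−2, 2.1 F mol−1, 10 °C, argon
Reagents that add atoms: none
Why: Anodic removal of two electrons and one proton from the b2 phenol of ring B, the hydroquinone monomethyl ether and the most easily oxidised site, gives a phenoxonium ion with positive charge on b1, b3 and b5; an ortho hydroxyl of ring A, held over b1 by the ketone bridge, adds to b1 and loses its proton, so the O–b1 bond and the furanone ring form together. The closest known reaction type is the oxidative dearomatising spirocyclisation of phenols by a tethered oxygen nucleophile, which turns 2-hydroxybenzophenones into grisadienediones with chemical oxidants and has anodic counterparts in fluorinated alcohols; it is applied here in the ortho-dienone sense, which is an extrapolation. The ring closes in a 5-exo-trig mode (a6 oxygen, a6, a1, carbonyl carbon, b1). Positions b3 and b5 are out of reach of the tether, and b2 and b6, which a six-membered closure could reach, give only a reversible hemiketal (b2) or carry no charge (b6, meta). The spiro carbon is the only new stereocentre; nothing in 17 biases it, so 18 should form as a racemate, which is acceptable because the centre becomes planar again in step 13. Selectivity for b1 over solvent capture at b5, over loss of a benzylic proton from the b3 prenyl group (ortho-quinone methide, then chromene) and over intermolecular C–C coupling with ring A rests on the intramolecular nucleophile, the non-nucleophilic and non-basic solvent and the high dilution. Selectivity over the prenyl alkenes and the acylphloroglucinol ring rests on the lower oxidation potential of the ring B phenol and on stopping near 2 F per mole; the two ortho hydroxyls of ring A are equivalent. Hydrogen evolution at the cathode consumes the released protons and keeps the medium near neutral, and the product is a fully substituted cyclohexa-2,4-dienone that cannot tautomerise and is too hindered to dimerise readily.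

Step 13
Reactants: 18 4,6-dihydroxy-5',6'-dimethoxy-3',4'-bis(3-methylbut-2-enyl)spiro[1-benzofuran-2,1'-cyclohexa-3',5'-diene]-2',3-dione
Product: 19 methyl 2-[2-hydroxy-5,6-dimethoxy-3,4-bis(3-methylbut-2-enyl)phenoxy]-4,6-dihydroxybenzoate (4-methylhydroatrovirinone)
Conditions: NaOMe (5 equiv), degassed MeOH, 0 °C → rt, argon; then AcOH
Reagents that add atoms: sodium methoxide in methanol, C[O-].[Na+]
Why: Retro-Claisen cleavage of a non-enolisable 1,3-diketone: methoxide adds to the furanone carbonyl and the tetrahedral intermediate expels b1 as the dienolate of ring B, which is an aromatic phenoxide, so the fragmentation is irreversible and gives ester, diaryl ether and free b2 hydroxyl at once while erasing the spiro centre. Exchange of methoxide at the methoxy-bearing dienone carbon is degenerate, and air is excluded because the product phenoxide is easily oxidised.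

## Compound list

1 | 2-methoxyhydroquinone (2-methoxybenzene-1,4-diol) | COc1cc(O)ccc1O | starting material
2 | 2-methoxy-1,4-bis(methoxymethoxy)benzene | COCOc1ccc(OCOC)c(OC)c1 | intermediate
3 | [2-methoxy-3,6-bis(methoxymethoxy)phenyl]lithium | [Li]c1c(OC)c(OCOC)ccc1OCOC | intermediate (not isolated)
4 | 2-methoxy-3,6-bis(methoxymethoxy)benzaldehyde | O=Cc1c(OC)c(OCOC)ccc1OCOC | intermediate
5 | 3,6-dihydroxy-2-methoxybenzaldehyde | O=Cc1c(OC)c(O)ccc1O | intermediate
6 | 3-chloro-3-methylbut-1-yne | C#CC(C)(C)Cl | starting material
7 | 2-methoxy-3,6-bis[(2-methylbut-3-yn-2-yl)oxy]benzaldehyde | O=Cc1c(OC)c(OC(C)(C)C#C)ccc1OC(C)(C)C#C | intermediate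
8 | 2-methoxy-3,6-bis[(2-methylbut-3-en-2-yl)oxy]benzaldehyde | O=Cc1c(OC)c(OC(C)(C)C=C)ccc1OC(C)(C)C=C | intermediate
9 | phloroglucinol (benzene-1,3,5-triol) | Oc1cc(O)cc(O)c1 | starting material
10 | 1,3,5-tris(methoxymethoxy)benzene | COCOc1cc(OCOC)cc(OCOC)c1 | intermediate
11 | [2,4,6-tris(methoxymethoxy)phenyl]lithium | [Li]c1c(OCOC)cc(OCOC)cc1OCOC | intermediate (not isolated)
12 | {2-methoxy-3,6-bis[(2-methylbut-3-en-2-yl)oxy]phenyl}[2,4,6-tris(methoxymethoxy)phenyl]methanol (racemic) | OC(c1c(OCOC)cc(OCOC)cc1OCOC)c1c(OC)c(OC(C)(C)C=C)ccc1OC(C)(C)C=C | intermediate
13 | {2-methoxy-3,6-bis[(2-methylbut-3-en-2-yl)oxy]phenyl}[2,4,6-tris(methoxymethoxy)phenyl]methanone | O=C(c1c(OCOC)cc(OCOC)cc1OCOC)c1c(OC)c(OC(C)(C)C=C)ccc1OC(C)(C)C=C | intermediate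
14 | {3-hydroxy-2-methoxy-4-(3-methylbut-2-enyl)-6-[(2-methylbut-3-en-2-yl)oxy]phenyl}[2,4,6-tris(methoxymethoxy)phenyl]methanone | O=C(c1c(OCOC)cc(OCOC)cc1OCOC)c1c(OC)c(O)c(CC=C(C)C)cc1OC(C)(C)C=C | intermediate (not isolated)
15 | [2,5-dihydroxy-6-methoxy-3,4-bis(3-methylbut-2-enyl)phenyl][2,4,6-tris(methoxymethoxy)phenyl]methanone | O=C(c1c(OCOC)cc(OCOC)cc1OCOC)c1c(OC)c(O)c(CC=C(C)C)c(CC=C(C)C)c1O | intermediate
16 | [2-hydroxy-5,6-dimethoxy-3,4-bis(3-methylbut-2-enyl)phenyl][2,4,6-tris(methoxymethoxy)phenyl]methanone | O=C(c1c(OCOC)cc(OCOC)cc1OCOC)c1c(OC)c(OC)c(CC=C(C)C)c(CC=C(C)C)c1O | intermediate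
17 | [2-hydroxy-5,6-dimethoxy-3,4-bis(3-methylbut-2-enyl)phenyl](2,4,6-trihydroxyphenyl)methanone | O=C(c1c(O)cc(O)cc1O)c1c(O)c(CC=C(C)C)c(CC=C(C)C)c(OC)c1OC | intermediate
18 | 4,6-dihydroxy-5',6'-dimethoxy-3',4'-bis(3-methylbut-2-enyl)spiro[1-benzofuran-2,1'-cyclohexa-3',5'-diene]-2',3-dione (racemic, one enantiomer drawn) | O=C1c2c(O)cc(O)cc2O[C@]13C(=O)C(CC=C(C)C)=C(CC=C(C)C)C(OC)=C3OC | intermediate
19 | methyl 2-[2-hydroxy-5,6-dimethoxy-3,4-bis(3-methylbut-2-enyl)phenoxy]-4,6-dihydroxybenzoate (4-methylhydroatrovirinone, achiral) | COC(=O)c1c(O)cc(O)cc1Oc1c(O)c(CC=C(C)C)c(CC=C(C)C)c(OC)c1OC | target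

## Step count and least certain steps

Total step count: 13. Longest linear sequence: 12 steps (steps 1–5 and 7–13, from 1 to 19); step 6 is a one-step side branch.

**Step 12 (key step).** The most likely failures are diversion of the phenoxonium ion and over-oxidation. Traces of water can add at b5 and lead to a quinone by loss of methanol. The b3 prenyl group can lose a benzylic proton and end as a chromene. The polyphenol can foul the anode or be oxidised further once some ring-opened phenol has formed. All of these follow from the cation being generated continuously at an electrode in the presence of unreacted material. The fallback separates oxidation from ring closure. It sets out from 17: one equivalent of PhI(OAc)2 in methanol at 0 °C should give the para-quinone monoketal 3,4,4-trimethoxy-5,6-bis(3-methylbut-2-enyl)-2-(2,4,6-trihydroxybenzoyl)cyclohexa-2,5-dien-1-one F1, the standard outcome for a para-methoxyphenol in a nucleophilic solvent. F1 is then dissolved in (CF3)2CHOH with a catalytic amount of CF3CO2H at 0 °C. Ionisation of one ketal methoxy group regenerates the same phenoxonium ion with no oxidant present, and the ring A hydroxyl closes on b1 with loss of methanol. The sequence comes back to the route at 18; any direct spirocyclisation during the first stage gives 18 as well.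

**Step 13.** Methoxide first deprotonates the ring A hydroxyls, and the resulting phenoxide makes the furanone carbonyl a vinylogous carboxylate. Addition there may become slow enough for attack at the dienone carbonyl (cleavage of the other bond at the spiro carbon, opening ring B) or air oxidation of the product phenoxide to compete. The fallback sets out from 18 and masks the acidic hydroxyls: allyl bromide and K2CO3 in DMF should give 5',6'-dimethoxy-3',4'-bis(3-methylbut-2-enyl)-4,6-bis(prop-2-enyloxy)spiro[1-benzofuran-2,1'-cyclohexa-3',5'-diene]-2',3-dione F2. NaOMe in methanol should then open it to methyl 2-[2-hydroxy-5,6-dimethoxy-3,4-bis(3-methylbut-2-enyl)phenoxy]-4,6-bis(prop-2-enyloxy)benzoate F3, because ring A can no longer form a phenoxide. Catalytic Pd(PPh3)4 with morpholine in THF (allyl transfer through a π-allyl complex of zerovalent palladium, to which the trisubstituted prenyl alkenes are inert) removes both allyl groups and comes back to the route at 19.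

**Step 11.** Acid may protonate a prenyl alkene before the last (para) acetal has gone, so that the b2 hydroxyl closes a chroman or methanol adds to the tertiary cation. The risk grows as ring A hydroxyls are freed and compete for the ketone hydrogen bond. The fallback sets out from 16 and replaces protic cleavage by silyl transfer: TMSOTf with 2,2'-bipyridyl in MeCN at 0 °C should convert the aryl acetals (and the free hydroxyl) into silyl ethers, giving [5,6-dimethoxy-3,4-bis(3-methylbut-2-enyl)-2-(trimethylsilyloxy)phenyl][2,4,6-tris(trimethylsilyloxy)phenyl]methanone F4, while bipyridyl captures the methoxymethyl cation. Water at neutral pH then hydrolyses F4 and the sequence comes back to the route at 17.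

**Step 9.** The tertiary allyl ether next to the diaryl ketone is crowded and attached to a good phenoxide leaving group. It may ionise and lose its allyl unit (as isoprene) instead of rearranging, or the second shift may lag and force prolonged heating. The fallback moves the sigmatropic step to the aldehyde, where the ortho substituent is small. It sets out from 8: heating in toluene should give 3,6-dihydroxy-2-methoxy-4,5-bis(3-methylbut-2-enyl)benzaldehyde F5, and MeI with K2CO3 should methylate the unchelated hydroxyl to 6-hydroxy-2,3-dimethoxy-4,5-bis(3-methylbut-2-enyl)benzaldehyde F6. Two equivalents of 11 (the first deprotonates the phenol) should add to give [2-hydroxy-5,6-dimethoxy-3,4-bis(3-methylbut-2-enyl)phenyl][2,4,6-tris(methoxymethoxy)phenyl]methanol F7. MnO2 in CH2Cl2 oxidises the benzylic carbinol and the sequence comes back to the route at 16.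

**Step 4.** Alkylation may stop at the mono-ether, because the hydroxyl ortho to the formyl group is held in a hydrogen bond and its phenoxide is a weak nucleophile toward the hindered tertiary electrophile. The fallback sets out from 5 and uses a Tsuji–Trost O-allylation: tert-butyl 2-methylbut-3-en-2-yl carbonate with catalytic Pd(PPh3)4 in THF. The phenoxide attacks the cationic 1,1-dimethylallyl palladium complex at its more substituted terminus, with the tert-butoxide released on decarboxylation as the only base. This gives the tertiary allyl ethers directly, skips 7 and the semihydrogenation, and comes back to the route at 8. It makes no new compound (F0). The drawback that keeps it out of the main route is possible leakage to linear prenyl ethers.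

## Further compounds

F1 | step 12 | 3,4,4-trimethoxy-5,6-bis(3-methylbut-2-enyl)-2-(2,4,6-trihydroxybenzoyl)cyclohexa-2,5-dien-1-one | O=C(c1c(O)cc(O)cc1O)C1=C(OC)C(OC)(OC)C(CC=C(C)C)=C(CC=C(C)C)C1=O
F2 | step 13 | 5',6'-dimethoxy-3',4'-bis(3-methylbut-2-enyl)-4,6-bis(prop-2-enyloxy)spiro[1-benzofuran-2,1'-cyclohexa-3',5'-diene]-2',3-dione (racemic, one enantiomer drawn) | O=C1c2c(OCC=C)cc(OCC=C)cc2O[C@]13C(=O)C(CC=C(C)C)=C(CC=C(C)C)C(OC)=C3OC
F3 | step 13 | methyl 2-[2-hydroxy-5,6-dimethoxy-3,4-bis(3-methylbut-2-enyl)phenoxy]-4,6-bis(prop-2-enyloxy)benzoate | COC(=O)c1c(OCC=C)cc(OCC=C)cc1Oc1c(O)c(CC=C(C)C)c(CC=C(C)C)c(OC)c1OC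
F4 | step 11 | [5,6-dimethoxy-3,4-bis(3-methylbut-2-enyl)-2-(trimethylsilyloxy)phenyl][2,4,6-tris(trimethylsilyloxy)phenyl]methanone | O=C(c1c(O[Si](C)(C)C)cc(O[Si](C)(C)C)cc1O[Si](C)(C)C)c1c(O[Si](C)(C)C)c(CC=C(C)C)c(CC=C(C)C)c(OC)c1OC
F5 | step 9 | 3,6-dihydroxy-2-methoxy-4,5-bis(3-methylbut-2-enyl)benzaldehyde | O=Cc1c(OC)c(O)c(CC=C(C)C)c(CC=C(C)C)c1O
F6 | step 9 | 6-hydroxy-2,3-dimethoxy-4,5-bis(3-methylbut-2-enyl)benzaldehyde | O=Cc1c(OC)c(OC)c(CC=C(C)C)c(CC=C(C)C)c1O
F7 | step 9 | [2-hydroxy-5,6-dimethoxy-3,4-bis(3-methylbut-2-enyl)phenyl][2,4,6-tris(methoxymethoxy)phenyl]methanol (racemic) | OC(c1c(OCOC)cc(OCOC)cc1OCOC)c1c(OC)c(OC)c(CC=C(C)C)c(CC=C(C)C)c1O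
F0 | step 4 | none | none
A1 | alternative 1 | methyl 2-[2-hydroxy-5,6-dimethoxy-3,4-bis(3-methylbut-2-enyl)phenoxy]-4,6-bis(methoxymethoxy)benzoate | COC(=O)c1c(OCOC)cc(OCOC)cc1Oc1c(O)c(CC=C(C)C)c(CC=C(C)C)c(OC)c1OC
A2 | alternative 1 | methyl 2-{[3-(2,9-dimethyldeca-2,5,8-trien-5-yl)-2,3-dimethoxy-4-oxocyclobut-1-en-1-yl]oxy}-4,6-bis(methoxymethoxy)benzoate (racemic, alkene geometry not fixed) | COC(=O)c1c(OCOC)cc(OCOC)cc1OC1=C(OC)C(OC)(C(CC=C(C)C)=CCC=C(C)C)C1=O
A3 | alternative 1 | dimethyl squarate (3,4-dimethoxycyclobut-3-ene-1,2-dione) | COC1=C(OC)C(=O)C1=O
A4 | alternative 2 | methyl 2-[2,5-dihydroxy-6-methoxy-3,4-bis(3-methylbut-2-enyl)phenoxy]-4,6-bis(methoxymethoxy)benzoate | COC(=O)c1c(OCOC)cc(OCOC)cc1Oc1c(O)c(CC=C(C)C)c(CC=C(C)C)c(O)c1OC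
A5 | alternative 2 | methyl 2-{2-methoxy-3,6-bis[(2-methylbut-3-en-2-yl)oxy]phenoxy}-4,6-bis(methoxymethoxy)benzoate | COC(=O)c1c(OCOC)cc(OCOC)cc1Oc1c(OC)c(OC(C)(C)C=C)ccc1OC(C)(C)C=C
A6 | alternative 3 | methyl 2-[5,6-dimethoxy-2-(methoxymethoxy)-3,4-bis(3-methylbut-2-enyl)phenoxy]-4,6-dihydroxybenzoate | COC(=O)c1c(O)cc(O)cc1Oc1c(OCOC)c(CC=C(C)C)c(CC=C(C)C)c(OC)c1OC
A7 | alternative 3 | dimethyl 2-acetyl-3-[5,6-dimethoxy-2-(methoxymethoxy)-3,4-bis(3-methylbut-2-enyl)phenoxy]pent-2-enedioate (alkene geometry not fixed) | COC(=O)CC(Oc1c(OCOC)c(CC=C(C)C)c(CC=C(C)C)c(OC)c1OC)=C(C(C)=O)C(=O)OC
A8 | alternative 3 | 2,3-dimethoxy-6-(methoxymethoxy)-4,5-bis(3-methylbut-2-enyl)phenol | COCOc1c(O)c(OC)c(OC)c(CC=C(C)C)c1CC=C(C)C
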